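**Plan**
Retrosynthesis: after the six phenol protecting groups are removed, both A-ring C1–C(=O) bonds are cut at once. The A–CH2–A' core is then cut at the bridge carbon to formaldehyde and two ester-blocked phloroglucinol units.
Enabling feature: on each ring B the ketone carbon (on C1) and the methyl carbon (on C6) are ortho neighbours. They can therefore arrive together as C1 (C=O) and C2 (CH2) of a benzocyclobutenone fused to ring B. A-ring C1 lies between the oxygens on C2 and C6, the site that two MOM ethers lithiate.
Forward, core: 4-O-methylation, CH2O bridging, loss of the blocking ester, four MOM ethers.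
Forward, ring B: MOM ether, aryne/ketene acetal [2+2] (the only ring formed, and opened again later), acetal hydrolysis.
Union: double lithiation, double carbonyl addition and double four-ring opening in one flask, then global MOM removal.
Stereochemistry: the target has no stereocentre, so none has to be set; the transient carbinol centres are erased.

Key step: step 8

Remark: the SMILES carries no stereodescriptor. The molecule has no stereocentre, and rotation about the aryl–carbonyl and aryl–CH2 bonds is taken as fast at room temperature, so it is treated as achiral.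

Step 1
Reactants: 1 methyl 2,4,6-trihydroxybenzoate
Product: 2 methyl 2,6-dihydroxy-4-methoxybenzoate
Conditions: Me2SO4 (1.0 equiv), K2CO3 (1.1 equiv), acetone, rt → 50 °C
Reagents that add atoms: dimethyl sulfate, COS(=O)(=O)OC
Why: Williamson-type O-methylation; the 2- and 6-hydroxyls are held in hydrogen bonds to the ester, so one equivalent of electrophile with a weak base should alkylate the free and more acidic 4-OH para to the ester.

Step 2
Reactants: 2 methyl 2,6-dihydroxy-4-methoxybenzoate (2 equiv); 3 formaldehyde
Product: 4 dimethyl 3,3'-methylenebis(2,6-dihydroxy-4-methoxybenzoate)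
Conditions: 37% aq. CH2O (0.5 equiv), KOH (20 mol %), MeOH–H2O, 0 °C → rt
Reagents that add atoms: none
Why: Base-catalysed phenol–formaldehyde condensation (hydroxymethylation, o-quinone methide, conjugate addition of a second phenolate); the ester blocks the carbon between the two hydroxyls, so only the equivalent C3/C5 sites can react, and the deficit of formaldehyde should hold the reaction at the dimer.

Step 3
Reactants: 4 dimethyl 3,3'-methylenebis(2,6-dihydroxy-4-methoxybenzoate)
Product: 6 bis(2,4-dihydroxy-6-methoxyphenyl)methane, via methylene-bridged diacid 5 (not isolated)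
Conditions: 2 M aq. NaOH (degassed), reflux; then HCl to pH 2, 60 °C
Reagents that add atoms: none
Why: Saponification followed by protodecarboxylation; 2,6-dihydroxybenzoic acids lose CO2 readily through ipso-protonation of the electron-rich ring, which removes the blocking group and frees the CH between the two hydroxyls.

Step 4
Reactants: 6 bis(2,4-dihydroxy-6-methoxyphenyl)methane
Product: 7 bis[6-methoxy-2,4-bis(methoxymethoxy)phenyl]methane
Conditions: NaH (5 equiv), MOMCl (5 equiv), DMF, 0 °C → rt
Reagents that add atoms: chloromethyl methyl ether (MOMCl), COCCl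
Why: Williamson etherification of the four phenoxides; the MOM acetals tolerate butyllithium and serve as the directing groups of step 8.

Step 5
Reactants: 8 4-bromo-3-methoxyphenol
Product: 9 1-bromo-2-methoxy-4-(methoxymethoxy)benzene
Conditions: NaH (1.2 equiv), MOMCl (1.2 equiv), DMF, 0 °C → rt
Reagents that add atoms: chloromethyl methyl ether (MOMCl), COCCl
Why: Williamson etherification of a single unhindered phenoxide; it gives a base-stable ether that falls off with the other MOM groups in the last step.

Step 6
Reactants: 9 1-bromo-2-methoxy-4-(methoxymethoxy)benzene; 10 ketene diethyl acetal (1,1-diethoxyethene)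
Product: 12 diethyl acetal of 6-methoxy-4-(methoxymethoxy)benzocyclobutenone, via 3-methoxy-5-(methoxymethoxy)benzyne 11 (not isolated)
Conditions: NaNH2 (3 equiv), 10 (2.5 equiv), THF, 65 °C
Reagents that add atoms: none
Why: Dehydrobromination can only use the single hydrogen ortho to bromine, so one aryne forms, and its polar [2+2] cycloaddition places the nucleophilic CH2 terminus of the ketene acetal on the aryne carbon remote from OMe and the acetal carbon next to OMe, as is usual for 3-alkoxyarynes.

Step 7
Reactants: 12 diethyl acetal of 6-methoxy-4-(methoxymethoxy)benzocyclobutenone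
Product: 13 6-methoxy-4-(methoxymethoxy)benzocyclobutenone
Conditions: p-TsOH·H2O (10 mol %), THF–H2O (4:1), rt
Reagents that add atoms: water, O
Why: Acid-catalysed acetal hydrolysis; the dialkyl ketal ionises to an oxocarbenium ion stabilised by the ortho-methoxy and para-MOMO groups and should hydrolyse under catalytic acid at room temperature, where an aryl MOM ether reacts far more slowly.

Step 8
Reactants: 7 bis[6-methoxy-2,4-bis(methoxymethoxy)phenyl]methane; 13 6-methoxy-4-(methoxymethoxy)benzocyclobutenone (2.2 equiv)
Product: 17 digriseophene A hexa-MOM ether, via dilithiated core 14 (not isolated), via bis(lithium benzocyclobutenoxide) 15 (not isolated), via bis(o-quinodimethane lithium enolate) 16 (not isolated)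
Conditions: n-BuLi (2.2 equiv), THF, 0 °C, 1 h; 13, THF, −78 °C; → rt; sat. aq. NH4Cl
Reagents that add atoms: none
Why: Each ring of 7 is deprotonated by directed ortho-metalation at the one CH flanked by two MOM ethers, and each C–Li of 14 adds 1,2 to the strained carbonyl of 13, which is tied back in the four-membered ring and cannot enolise without forming a benzocyclobutadiene, so addition should prevail despite the four ortho substituents. On warming, each alkoxide of 15 undergoes an oxyanion-accelerated conrotatory 4π electrocyclic opening of the carbinol–CH2 bond with oxygen rotating outward, and the dienolate 16 is protonated at its exocyclic CH2 on quenching, which delivers the ketone and the ring-B methyl group together with release of ring strain. The closest known reaction type is aryllithium addition to benzocyclobutenones followed by base-induced isomerisation of the 1-arylbenzocyclobutenols to 2-methylbenzophenones, here run twice on one molecule. No ring is closed (two four-membered rings are opened) and no stereocentre remains, since the two carbinol centres of 15 form without control and are erased on opening. Site selectivity of lithiation is needed and is secured by cooperative chelation of lithium by two MOM groups, while the methoxy group, buttressed by the benzylic CH2, turns its methyl toward the competing CH and the electron-rich diarylmethane CH2 is kinetically much less acidic. Bond selectivity in the opening is needed as well and rests on the pericyclic pathway, which can break only the carbinol–CH2 bond, and 13 is kept close to stoichiometric so that 16 meets no ketone.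

Step 9
Reactants: 17 digriseophene A hexa-MOM ether
Product: 18 digriseophene A
Conditions: conc. HCl (cat.), MeOH–THF, 45 °C
Reagents that add atoms: none
Why: Acid-catalysed transacetalisation of the six MOM ethers; methanol carries off each CH2 unit as dimethoxymethane so that no free formaldehyde can re-bridge the electron-rich rings, and the aryl methyl ethers, the ketones and the diarylmethane should be untouched.

**Compound list**
1 | methyl 2,4,6-trihydroxybenzoate | COC(=O)c1c(O)cc(O)cc1O | starting material
2 | methyl 2,6-dihydroxy-4-methoxybenzoate | COC(=O)c1c(O)cc(OC)cc1O | intermediate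
3 | formaldehyde | C=O | starting material
4 | dimethyl 3,3'-methylenebis(2,6-dihydroxy-4-methoxybenzoate) | COC(=O)c1c(O)cc(OC)c(Cc2c(OC)cc(O)c(C(=O)OC)c2O)c1O | intermediate
5 | 3,3'-methylenebis(2,6-dihydroxy-4-methoxybenzoic acid), not isolated | OC(=O)c1c(O)cc(OC)c(Cc2c(OC)cc(O)c(C(=O)O)c2O)c1O | intermediate
6 | bis(2,4-dihydroxy-6-methoxyphenyl)methane | COc1cc(O)cc(O)c1Cc1c(OC)cc(O)cc1O | intermediate
7 | bis[6-methoxy-2,4-bis(methoxymethoxy)phenyl]methane | COc1cc(OCOC)cc(OCOC)c1Cc1c(OC)cc(OCOC)cc1OCOC | intermediate
8 | 4-bromo-3-methoxyphenol | COc1cc(O)ccc1Br | starting material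
9 | 1-bromo-2-methoxy-4-(methoxymethoxy)benzene | COCOc1ccc(Br)c(OC)c1 | intermediate
10 | ketene diethyl acetal (1,1-diethoxyethene) | C=C(OCC)OCC | starting material
11 | 3-methoxy-5-(methoxymethoxy)benzyne, not isolated | COC1=CC(OCOC)=CC#C1 | intermediate
12 | 1,1-diethoxy-6-methoxy-4-(methoxymethoxy)benzocyclobutene | CCOC1(OCC)Cc2cc(OCOC)cc(OC)c21 | intermediate
13 | 6-methoxy-4-(methoxymethoxy)benzocyclobutenone (methoxy next to the carbonyl-bearing ring carbon) | COc1cc(OCOC)cc2c1C(=O)C2 | intermediate
14 | bis[3-lithio-6-methoxy-2,4-bis(methoxymethoxy)phenyl]methane, not isolated | COc1cc(OCOC)c([Li])c(OCOC)c1Cc1c(OC)cc(OCOC)c([Li])c1OCOC | intermediate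
15 | bis(lithium 1-arylbenzocyclobutenoxide), mixture of diastereomers at the two carbinol carbons, not isolated | [Li]OC1(Cc2cc(OCOC)cc(OC)c21)c1c(OCOC)cc(OC)c(Cc2c(OC)cc(OCOC)c(C3(O[Li])Cc4cc(OCOC)cc(OC)c43)c2OCOC)c1OCOC | intermediate
16 | bis(o-quinodimethane lithium enolate), enolate geometry lost on protonation and left open, not isolated | [Li]OC(=C1C(=C)C=C(OCOC)C=C1OC)c1c(OCOC)cc(OC)c(Cc2c(OC)cc(OCOC)c(C(O[Li])=C3C(=C)C=C(OCOC)C=C3OC)c2OCOC)c1OCOC | intermediate
17 | digriseophene A hexa-MOM ether | COc1cc(OCOC)c(C(=O)c2c(C)cc(OCOC)cc2OC)c(OCOC)c1Cc1c(OC)cc(OCOC)c(C(=O)c2c(C)cc(OCOC)cc2OC)c1OCOC | intermediate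
18 | digriseophene A (achiral) | COc1cc(O)c(C(=O)c2c(C)cc(O)cc2OC)c(O)c1Cc1c(OC)cc(O)c(C(=O)c2c(C)cc(O)cc2OC)c1O | target

Total step count: 9
Longest linear sequence: 6 (steps 1, 2, 3, 4, 8, 9)

**Steps most likely to fail**

Step 8.
- What may go wrong: the second addition may stall because a di-ortho-alkoxy aryllithium meets a carbonyl flanked by a methoxy group. Part of the lithiation may occur at the CH next to the methoxy group. The alkoxide may also fragment toward the methoxy-stabilised aryl anion instead of opening electrocyclically.
- Fallback (aldehyde addition, then oxidation): it sets out from 13 and from 14, generated from 7 as in step 8. NaBH4 in MeOH at 0 °C would reduce 13 to racemic 6-methoxy-4-(methoxymethoxy)benzocyclobutenol F1.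
- Neutral thermal ring opening and tautomerisation of this alcohol (toluene, 110 °C) would give 2-methoxy-4-(methoxymethoxy)-6-methylbenzaldehyde F2.
- Addition of 14 to two equivalents of this aldehyde at −78 °C would give the hexa-MOM bis(diarylcarbinol) F3 as a diastereomer mixture. Dess–Martin oxidation of both carbinols in CH2Cl2 would come back to the route at 17.

Step 2.
- What may go wrong: condensation may continue at the second free ring position of the dimer, giving trimers and higher oligomers.
- Fallback (halogen blocking group): it sets out from 2. One equivalent of NBS in MeCN at 0 °C would give methyl 3-bromo-2,6-dihydroxy-4-methoxybenzoate F4, which keeps only one nucleophilic ring carbon.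
- Condensation with formaldehyde under the conditions of step 2 can then stop only at dimethyl 3,3'-methylenebis(5-bromo-2,6-dihydroxy-4-methoxybenzoate) F5.
- Hydrogenolysis of both C–Br bonds (H2, Pd/C, NaOAc, MeOH) would come back to the route at 4.

Step 3.
- What may go wrong: in hot alkali a phenolate may expel the neighbouring ring by retro-conjugate addition, which scrambles the methylene bridge. The polyphenolate may also be oxidised by air.
- Fallback (cap the phenols first, decarboxylate under metal catalysis): it sets out from 4. NaH and MOMCl in DMF would give dimethyl 3,3'-methylenebis[4-methoxy-2,6-bis(methoxymethoxy)benzoate] F6, which has no phenolate left to trigger bridge cleavage.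
- Forcing saponification (KOH, EtOH–H2O, reflux) would give 3,3'-methylenebis[4-methoxy-2,6-bis(methoxymethoxy)benzoic acid] F7.
- Silver-catalysed protodecarboxylation (Ag2CO3 cat., AcOH cat., DMSO, 120 °C) would come back to the route at 7, bypassing 5 and 6.

**Further compounds**
F1 | step 8 | 6-methoxy-4-(methoxymethoxy)benzocyclobutenol (racemic) | COc1cc(OCOC)cc2c1C(O)C2
F2 | step 8 | 2-methoxy-4-(methoxymethoxy)-6-methylbenzaldehyde | COCOc1cc(C)c(C=O)c(OC)c1
F3 | step 8 | hexa-MOM bis(diarylcarbinol), mixture of diastereomers | COc1cc(OCOC)c(C(O)c2c(C)cc(OCOC)cc2OC)c(OCOC)c1Cc1c(OC)cc(OCOC)c(C(O)c2c(C)cc(OCOC)cc2OC)c1OCOC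
F4 | step 2 | methyl 3-bromo-2,6-dihydroxy-4-methoxybenzoate | COC(=O)c1c(O)cc(OC)c(Br)c1O
F5 | step 2 | dimethyl 3,3'-methylenebis(5-bromo-2,6-dihydroxy-4-methoxybenzoate) | COC(=O)c1c(O)c(Br)c(OC)c(Cc2c(OC)c(Br)c(O)c(C(=O)OC)c2O)c1O
F6 | step 3 | dimethyl 3,3'-methylenebis[4-methoxy-2,6-bis(methoxymethoxy)benzoate] | COC(=O)c1c(OCOC)cc(OC)c(Cc2c(OC)cc(OCOC)c(C(=O)OC)c2OCOC)c1OCOC
F7 | step 3 | 3,3'-methylenebis[4-methoxy-2,6-bis(methoxymethoxy)benzoic acid] | OC(=O)c1c(OCOC)cc(OC)c(Cc2c(OC)cc(OCOC)c(C(=O)O)c2OCOC)c1OCOC
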